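The runs come from a simulation from invented constants; the scatter is artificial.

The G left over at the end of a flask is the reading to watch when the run is repeated, and near the asked time we reckon from it, as an estimate, the X that stands beside it.

| flask | G | L | remark | time |
|---|---|---|---|---|
| green | 0.13 M | 1.05 equiv (fed, over 15 min) | run made earlier; the fed solution adds 1.0 times the starting volume |  |
| red | 0.40 M | 1.05 equiv (fed, over 15 min) | run made earlier; the fed solution adds 1.0 times the starting volume |  |
| elm | 0.20 M | 1.10 equiv (fed, over 15 min) | the fed solution adds 1.0 times the starting volume | 1.5 h |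
| cedar | 0.20 M | 1.60 equiv (fed, over 15 min) | the fed solution adds 1.0 times the starting volume | 1.5 h |
| larch | 0.20 M | 2.40 equiv (fed, over 15 min) | the fed solution adds 1.0 times the starting volume | 1.5 h |

| run | time / min | Q / % | Z / % | X / % | G / % | J / % |
|---|---|---|---|---|---|---|
| green | 4.00 | 0 | 0 | 1.4 | 99.0 | 0 |
| green | 12.0 | 0 | 0.2 | 8.2 | 91.3 | 0 |
| green | 20.0 | 0.4 | 1.2 | 16.4 | 82.1 | 0.2 |
| green | 30.0 | 0.1 | 2.4 | 23.6 | 72.6 | 0.3 |
| red | 4.00 | 0 | 0.4 | 3.8 | 96.6 | 0 |
| red | 12.0 | 0.1 | 1.3 | 19.5 | 77.8 | 0.4 |
| red | 20.0 | 1.5 | 4.7 | 30.9 | 61.1 | 0.2 |
| red | 30.0 | 2.8 | 6.0 | 37.3 | 48.3 | 0.6 |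

(scatter of a reading: 0.3 percentage points)

- amounts are per litre of the starting volume; all of the dose is in the solution fed
- a reading of Z is of its free form alone

- which of these there is most of at the end, counted by the G in it, elm (Z / Q / X / J / G)
- which of these there is most of at the end, counted by the G in it, cedar (Z / Q / X / J / G)
- which of these there is most of at the end, counted by the G in it, larch (Z / Q / X / J / G)
- final amount of the leader among these, as a percentage of the G charged, in elm
- final amount of the leader among these, as a percentage of the G charged, in cedar
- final amount of the leader among these, as a percentage of the G charged, in larch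

X is made as G takes up L and is spent as X takes up L, so two rates stand against each other: the rate of making, proportional to c(G) times c(L), and the rate of spending, proportional to c(X) times c(L). The feed and the dilution enter both through the same c(L), so their ratio holds c(X)/c(G) and the ratio of the two rate constants. We call that constant ratio κ, the selectivity factor, the rate constant for spending X over the one for making it.

We read it in the red run between 20.0 min and 30.0 min, where X gained 6.4 percentage points while G lost 13 points. The part of the spent G that did not stay as X, divided by the mean c(X)/c(G), gives κ = 0.802, a reading that carries the scatter of 0.3 points.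

X stops rising when c(X)/c(G) reaches 1.25, and red was still below that, at 0.772. As fractions of the G charged, X is G left raised to the power κ, less G left, divided by the amount by which κ falls short of one. That curve crests at 40.9 % of X with 32.8 % of G left.

Counting two L for each G taken past X, the crest costs 0.935 equivalents of L. So we put elm near the crest and larch, with more L charged than that, past it with less X.

The forecast named X, X and X as leaders in elm, cedar and larch, at 41 %, 42 % and 35 %, and called elm “a close call”.

The flasks gave X at 40.1 % in elm, X at 38.9 % in cedar and X at 30.3 % in larch.

    Z ⇌ E (K = 28.0, k = 1.00 × 10⁻⁴ s⁻¹)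
    G + Z → D (k = 0.00270 M⁻¹ s⁻¹)
    L + Z → Q (k = 0.00610 M⁻¹ s⁻¹)
    L + Q → J (k = 0.00340 M⁻¹ s⁻¹)
    G + L → X (k = 0.00380 M⁻¹ s⁻¹)
    L + X → Z (k = 0.00300 M⁻¹ s⁻¹)

Elm ended with 35.1 % of G, beside the crest at 32.8 %. Larch went past the crest: its leftover G of 9.80 % puts the curve, with κ as read, at 28.9 % of X, and the flask holds 30.3 %. The neighbouring flask is cedar charged with 4.00 equiv of L, the other charges and the time held. There G is down to 1.89 % while 26 % of the L remains. The curve at that G gives 11.4 % of X, and the flask holds 12.3 %.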